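## Structural features

The target is (3S,4S,6S)-4,10-dibromo-1,5,5,9-tetramethylspiro[5.5]undeca-1,9-dien-3-ol, a chamigrene-type spirocycle in which two cyclohexene rings share the quaternary carbon C6. Ring A (C1 to C6) carries a methyl group on the C1=C2 alkene, an allylic hydroxyl at C3, a secondary bromide at C4 and a gem-dimethyl carbon C5; ring B (C6 to C11) holds a tetrasubstituted C9=C10 alkene with a methyl group on C9 and a bromine on C10. C6 stands between the quaternary C5 and the fully substituted C1, so two quaternary carbons are neighbours, and C6 is stereogenic only through differences two bonds away (C1 against C5, C7 against C11). C3 and C4 are adjacent stereocentres with hydroxyl and bromine trans: the hydroxyl lies on the face of ring A that carries C7 and the bromine on the face that carries C11. The fragile groups are the trans-bromohydrin (epoxide closure or elimination with base), the allylic alcohol (ionisation with acid) and the vinyl bromide (low-valent metals, radical or dissolving-metal reduction). The real difficulty is stereochemical: the configuration of C6, and of C4 relative to it, must be read from the small difference between the C7 and C11 methylene groups, and the trans-bromohydrin is not the epimer that hydride reduction of an α-bromo ketone beside an axial methyl group is expected to give. The key step exploits the oxygen at C3 lying para to C6 with methyl groups on both C1 and C5, which is the substitution pattern of 3,5-dimethylphenol, together with the cis placement of C8 and C11 on the C9=C10 alkene, which lets C11 be offered to the para carbon as an allylic electrophile.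

## Logic of the disconnections

**22 from 21.** The O–acyl bond of an ester at C3 is cut. An ester is the one derivative of the alcohol that can carry a second, enantiopure stereogenic unit, so the last step is only a deprotection in which the resolving group leaves. The demand is a cleavage that never generates a free alkoxide next to the trans bromide; a hydride at low temperature meets it.

**21 from 19 and 20.** The C3–O bond is cut with inversion. Hydroxyl and bromine are trans in 22, whereas reduction of 18 is expected to give the cis alcohol 19, so an SN2 displacement at the allylic C3 corrects the configuration. With the enantiopure acid 20 as the nucleophile, the same operation turns racemic 19 into two separable diastereomers, so inversion and resolution cost one step. The demands are that substitution outruns elimination toward C4 and that the two esters separate.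

**19 from 18.** The C3–H bond is cut. The ketone is what the phenol oxygen becomes, and it keeps C4 enolisable for equilibration. The forward step needs hydride delivery from the C7 face, opposite the axial methyl group on C5.

**18 from 15.** The C5–CH3 and C4–Br bonds are cut. Conjugate methyl addition to one enone arm creates the gem-dimethyl carbon and, through its silyl dienol ether 16, a regiodefined nucleophile for bromination at C4. The gain is large: 15 is achiral. The two arms of 15 are enantiotopic, but the attacked carbon becomes CMe2, so the facial preference of a chiral copper catalyst would leave no trace in the product. Enantioselection would then rest only on telling the C7 from the C11 methylene. The step is therefore run without a chiral agent, C6 is formed as a racemate, and the absolute configuration is deferred to 21. C4 is set relative to C6 under thermodynamic control: the spiro junction holds ring A with C7 pseudoaxial, and the epimer with equatorial bromine on the C11 face (18) is the relaxed one. The demands are a single addition at a fully substituted β-carbon beside the spiro centre and complete equilibration of 17 to 18.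

**15 from 13 (through 14).** The C6–C11 bond is cut, which opens ring B and restores the arene. This removes the spiro centre, one ring and the adjacent-quaternary problem in one stroke and leads back to a flat phenol ether. The phenoxide is not isolated as the phenol but released from the silyl ether 13 by fluoride, so the allylic chloride never meets acid and one step is saved. The demand is intramolecular para C-alkylation in preference to intermolecular O-alkylation.

**13 from 12 from 11.** The C11–Cl bond and then the two C11–H bonds are cut (chloride from alcohol, alcohol from ester). These are functional-group changes at a primary allylic carbon. They must not move the alkene or change its geometry, which holds because SN2' attack would have to occur at the fully substituted C9.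

**11 from 9.** The C9–CH3 and C10–Br bonds are cut across the alkene to give an alkyne. Syn addition of methyl and copper followed by bromination with retention places C8 and the ester carbon C11 cis, exactly the geometry the ring closure needs, without any E/Z separation. The demand is that the alkenylcopper 10 keeps its configuration until it is brominated.

**9 from 6 and 7; 6 from 5.** The C10–C11 bond is cut (acetylide plus chloroformate 7) and the alkyne C–H is traced back to a C–Si bond. This gives a simple terminal alkyne. The demand is selective removal of the alkynyl silyl group in the presence of the aryl silyl ether.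

**5 from 2 and 3; 2 from 1.** The aryl–C7 bond is cut (Negishi coupling) and then the O–Si bond. This reduces the carbon skeleton to three commercial pieces (1, 3, 7) plus two methyl groups. The demand is an sp2–sp3 coupling at an aryl bromide flanked by two methyl groups.

## Other disconnections considered

**Alternative 1:** The cut takes C2 and C3 out of ring A: the C1–C2 and C3–C4 bonds are disconnected, ring A shrinks to the spiro-fused cyclobutanone A2, and the two carbons come from ethoxyethyne A3.
- Forward step: zerovalent nickel would couple the carbonyl carbon C1 with the alkyne, β-carbon elimination would open the strained ring at C1–C4, and reductive elimination would close ring A as the vinylogous ester A1. The C10 ketal of A1 stands in for the ring B bromoalkene.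
- In favour: the spiro centre and the gem-dimethyl carbon exist before ring A does, so no enantiotopic arms have to be told apart and no resolution is needed; on this point the alternative is better than the chosen plan. The 1,3-oxygen pattern of A1 would give the C1-methyl enone by methyl addition at C1 and acidic transposition, which is the equal of the conjugate methylation of step 9.
- Against: A2 already contains the two adjacent quaternary carbons and would have to be made as one enantiomer, so the hardest problem is moved, not solved. A terminal alkoxyalkyne lies outside the internal alkynes normally used in this insertion and may oligomerise. β-Carbon elimination must choose C1–C4 over C1–C6. Methyl addition at the C1 carbonyl is neopentyl-like.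
- Comparison: structurally it leaves ring B as a ketal that still needs methylation at C9 and regiocontrolled conversion into the tetrasubstituted bromoalkene, whereas step 8 closes ring B finished. Mechanistically it rests on a strain-driven organometallic step with two open selectivity questions, against a polar closure with one. In step count it would be clearly longer.

**Alternative 2:** The cut is the C1–C6 bond of ring A, leading to the acyclic Z β-iodoenone A5 attached to a 1,4-cyclohexadiene.
- Forward step: zerovalent palladium would insert into the C–I bond, the alkenylpalladium would add across the C6=C7 alkene in a 6-exo sense, and β-hydride elimination toward C8 would release the spiro trienone A4. A chiral ligand would fix C6.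
- In favour: the spiro centre would be set by catalysis and ring A would arrive complete, with gem-dimethyl group, C1 methyl and C3 ketone. No conjugate addition beside the spiro carbon and no resolution would be needed; in both respects the alternative is better than the chosen plan. Both plans close a six-membered ring onto C6 in an exo mode, which is equal.
- Against: the insertion must build a quaternary carbon directly beside the gem-dimethyl carbon, a congested migratory insertion whose enantioselectivity cannot be predicted with confidence. The 1,4-dienyl enol ether of A5 is prone to acid-induced isomerisation or hydrolysis.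
- Comparison: A4 carries a methoxy group at C10 and an extra C7=C8 alkene. The C7=C8 alkene would have to be saturated without touching the enone or the enol ether. The C10 oxygen would have to be exchanged for bromine with the alkene kept at C9=C10, for which no direct method exists. The step count would therefore equal or exceed that of the chosen plan, which carries the vinyl bromide through from step 5.

**Alternative 3:** The cut removes C10 from ring B: the C9–C10 and C10–C11 bonds are disconnected, ring B contracts to the cyclopentene of the spiro[4.5]decadienone A7, and C10 with its bromine comes from dibromocarbene A8.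
- Forward step: A8 would add to the C9=C11 alkene; the fused dibromocyclopropane would open with loss of bromide, breaking C9–C11, and the allyl cation would be captured to give A6.
- In favour: the vinyl bromide at C10 beside the C9 methyl group would arise in the key step itself with no alkene-geometry question, which is better than step 5. The electron-poor enone alkene should not compete for the electrophilic carbene. C6 would come from a purchased stereocentre of an ionone, A9, without an asymmetric step.
- Against: the additional bromine at C11 sits on a secondary allylic carbon beside the spiro centre and would have to be removed without allylic transposition and without touching the vinyl bromide or the enone. Cation capture at the tertiary C9 is a competing outcome. A7 requires a carbene C–H insertion at the doubly flanked ring methine, in competition with cyclopropanation of the ring alkene, and a regiocontrolled placement of the cyclopentene alkene.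
- Comparison: by the most direct mapping the (S)-enantiomer of A9 is required, and the usual commercial material is racemic, so the chiral-pool advantage would in practice also be a resolution, equal to the chosen plan. The end game from ring A enone to bromohydrin would be the same as steps 9 to 12, again equal. Overall the route would be longer and its key step leaves one more functional group to correct.

Key step: step 8

Assumption: 16, 17, 18 and 19 are racemates; their names and SMILES show the enantiomer that leads to 22, and the absolute configuration enters with 20 in step 11.

## Route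

Step 1
Reactants: 1 4-bromo-3,5-dimethylphenol
Product: 2 (4-bromo-3,5-dimethylphenoxy)tri(propan-2-yl)silane
Conditions: i-Pr3SiCl (1.1 equiv), imidazole (2 equiv), DMF, 0 °C to rt
Reagents that add atoms: chlorotri(propan-2-yl)silane, CC(C)[Si](Cl)(C(C)C)C(C)C
Why: Standard silylation of a phenol; the bulky silyl ether should withstand the organozinc, organolithium, cuprate and hydride reagents and brief carbonate methanolysis that follow, shields both ring positions ortho to oxygen from electrophilic bromine, and is the latent phenoxide of step 8.

Step 2
Reactants: 2 (4-bromo-3,5-dimethylphenoxy)tri(propan-2-yl)silane; 3 (4-bromobut-1-yn-1-yl)trimethylsilane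
Product: 5 trimethyl{4-[2,6-dimethyl-4-(tri(propan-2-yl)silyloxy)phenyl]but-1-yn-1-yl}silane, via organozinc bromide 4 (not isolated)
Conditions: 3 (1.5 equiv), Zn dust, LiCl, THF, 40 °C; then 2, Pd(OAc)2 (2 mol %), SPhos (4 mol %), THF, 50 °C
Reagents that add atoms: none
Why: Negishi coupling: LiCl-assisted insertion of zinc into the primary bromide gives 4, and the bulky electron-rich biarylphosphine lets zerovalent palladium insert into the doubly ortho-substituted aryl bromide and eliminate reductively faster than β-hydride loss; both silyl groups are inert to the organozinc.

Step 3
Reactants: 5 trimethyl{4-[2,6-dimethyl-4-(tri(propan-2-yl)silyloxy)phenyl]but-1-yn-1-yl}silane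
Product: 6 [4-(but-3-yn-1-yl)-3,5-dimethylphenoxy]tri(propan-2-yl)silane
Conditions: K2CO3 (0.3 equiv), MeOH/THF, 0 °C to rt, short reaction time
Reagents that add atoms: none
Why: Methanolysis of the alkynyl C–Si bond, which is cleaved far faster than the hindered aryl triisopropylsilyl ether, so brief exposure at or below room temperature should remove only the trimethylsilyl group.

Step 4
Reactants: 6 [4-(but-3-yn-1-yl)-3,5-dimethylphenoxy]tri(propan-2-yl)silane; 7 ethyl chloroformate
Product: 9 ethyl 5-[2,6-dimethyl-4-(tri(propan-2-yl)silyloxy)phenyl]pent-2-ynoate, via lithium acetylide 8 (not isolated)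
Conditions: n-BuLi (1.05 equiv), THF, −78 °C; then 7 (1.5 equiv), −78 °C to 0 °C
Reagents that add atoms: none
Why: Deprotonation of the terminal alkyne and C-acylation of the lithium acetylide with a chloroformate, a standard ynoate synthesis; the ester carbon introduced here becomes C11.

Step 5
Reactants: 9 ethyl 5-[2,6-dimethyl-4-(tri(propan-2-yl)silyloxy)phenyl]pent-2-ynoate
Product: 11 ethyl (2E)-2-bromo-5-[2,6-dimethyl-4-(tri(propan-2-yl)silyloxy)phenyl]-3-methylpent-2-enoate, via alkenyl(methyl)cuprate 10 (not isolated)
Conditions: Me2CuLi (from CuI and 2 MeLi, 1.2 equiv), THF, −78 °C; then NBS (1.3 equiv) in THF, −78 °C; aq NH4Cl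
Reagents that add atoms: lithium dimethylcuprate, [Li+].C[Cu-]C; N-bromosuccinimide, O=C1CCC(=O)N1Br
Why: Syn carbocupration (conjugate addition) of the ynoate followed by electrophilic bromination of the C–Cu bond with retention; methyl and copper add to the same side, so the C8 chain ends cis to the ester carbon, and at −78 °C the alkenylcopper should not equilibrate through its allenoate form.

Step 6
Reactants: 11 ethyl (2E)-2-bromo-5-[2,6-dimethyl-4-(tri(propan-2-yl)silyloxy)phenyl]-3-methylpent-2-enoate
Product: 12 (2E)-2-bromo-5-[2,6-dimethyl-4-(tri(propan-2-yl)silyloxy)phenyl]-3-methylpent-2-en-1-ol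
Conditions: i-Bu2AlH (2.5 equiv), CH2Cl2, −78 °C; aq potassium sodium tartrate (KNaC4H4O6)
Reagents that add atoms: none
Why: 1,2-Reduction of an unsaturated ester to the allylic alcohol with an aluminium hydride; at −78 °C the vinyl bromide, the alkene geometry and the aryl silyl ether should be untouched.

Step 7
Reactants: 12 (2E)-2-bromo-5-[2,6-dimethyl-4-(tri(propan-2-yl)silyloxy)phenyl]-3-methylpent-2-en-1-ol
Product: 13 {4-[(3E)-4-bromo-5-chloro-3-methylpent-3-en-1-yl]-3,5-dimethylphenoxy}tri(propan-2-yl)silane
Conditions: PPh3 (1.3 equiv), CCl4 (3 equiv), CH2Cl2, 0 °C to rt
Reagents that add atoms: tetrachloromethane, ClC(Cl)(Cl)Cl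
Why: Appel reaction: chloride displaces the oxyphosphonium group by SN2 at the primary allylic carbon under neutral conditions; allylic transposition is not expected because it would require attack at the fully substituted C9.

Step 8
Reactants: 13 {4-[(3E)-4-bromo-5-chloro-3-methylpent-3-en-1-yl]-3,5-dimethylphenoxy}tri(propan-2-yl)silane
Product: 15 10-bromo-1,5,9-trimethylspiro[5.5]undeca-1,4,9-trien-3-one, via ammonium phenolate 14 (not isolated)
Conditions: Bu4NF (1.3 equiv), THF, slow addition of 13 (final 0.005 M), 0 °C to 50 °C
Reagents that add atoms: none
Why: Fluoride cleaves the aryl O–Si bond of 13 and releases the tetrabutylammonium phenolate 14, an ambident nucleophile with charge at oxygen and at the ortho and para carbons. Its para carbon C6 displaces chloride from the allylic carbon C11 in an intramolecular SN2 reaction, which forms the C6–C11 bond and converts the arene into the cross-conjugated dienone 15. The closest known reaction type is the intramolecular para C-alkylation of phenoxides to spirocyclohexadienones (alkylative dearomatisation), including its fluoride-triggered form from aryl silyl ethers. Ring B (C6 to C11) closes in a 6-exo-tet mode with the C–Cl bond outside the new ring, and the E alkene holds C8 and C11 cis so that the electrophilic carbon is kept over the ring. No stereocentre is formed, since 15 has a mirror plane through C3, C6, C7 and C11. The selectivity needed is C- over O-alkylation: within one molecule the oxygen and the ortho carbons cannot reach C11, so only intermolecular O-alkylation competes, and slow addition at high dilution suppresses it. SN2' attack at C9 would give a four-membered ring and is not expected, and the two methyl groups beside C6 lie in the ring plane and do not block the perpendicular approach of C11.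

Step 9
Reactants: 15 10-bromo-1,5,9-trimethylspiro[5.5]undeca-1,4,9-trien-3-one
Product: 18 rac-(4S,6S)-4,10-dibromo-1,5,5,9-tetramethylspiro[5.5]undeca-1,9-dien-3-one, via silyl dienol ether 16 (not isolated), via C4-epimeric bromoketone 17 (not isolated)
Conditions: Me2CuLi (from CuI and 2 MeLi, 1.5 equiv), Me3SiCl (3 equiv), THF, −78 °C to −30 °C; Et3N, pentane, aq NH4Cl/NH3 (pH 8), crude 16; NBS (1.05 equiv), THF, −78 °C to 0 °C; DBU (0.2 equiv), CH2Cl2, rt
Reagents that add atoms: lithium dimethylcuprate, [Li+].C[Cu-]C; N-bromosuccinimide, O=C1CCC(=O)N1Br
Why: Silyl-accelerated cuprate conjugate addition to one arm of the dienone, bromination of the silyl dienol ether at its nucleophilic C4, and base-catalysed enolisation that equilibrates C4 (no elimination is possible because C5 bears no hydrogen); C6 arises as a racemate because the two arms are enantiotopic and no chiral agent is present, and C4 should settle as the epimer with equatorial bromine on the C11 face, because the spiro junction holds ring A with C7 pseudoaxial (the alternative pucker drives the C1 methyl group into the axial hydrogen on C8) and bromine on the C7 face would be syn-axial to C7.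

Step 10
Reactants: 18 rac-(4S,6S)-4,10-dibromo-1,5,5,9-tetramethylspiro[5.5]undeca-1,9-dien-3-one
Product: 19 rac-(3R,4S,6S)-4,10-dibromo-1,5,5,9-tetramethylspiro[5.5]undeca-1,9-dien-3-ol
Conditions: i-Bu2AlH (1.2 equiv), CH2Cl2, −78 °C; aq potassium sodium tartrate (KNaC4H4O6)
Reagents that add atoms: none
Why: 1,2-Reduction of an α'-bromo enone by an aluminium hydride; the axial methyl group on C5 blocks the C11 face of the carbonyl, so hydride should enter from the C7 face and place the new hydroxyl axial and cis to bromine (substrate control), the usual outcome for α-bromo cyclohexanones with a syn-axial β-methyl group.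

Step 11
Reactants: 19 rac-(3R,4S,6S)-4,10-dibromo-1,5,5,9-tetramethylspiro[5.5]undeca-1,9-dien-3-ol; 20 (2S)-2-methoxy-2-phenylacetic acid
Product: 21 (3S,4S,6S)-4,10-dibromo-1,5,5,9-tetramethylspiro[5.5]undeca-1,9-dien-3-yl (2S)-2-methoxy-2-phenylacetate
Conditions: 20 (1.5 equiv), PPh3 (1.6 equiv), DIAD (1.6 equiv), THF, 0 °C to rt; chromatographic separation of the two diastereomeric esters
Reagents that add atoms: none
Why: Mitsunobu reaction: the carboxylate displaces the activated axial oxygen at the allylic C3 by SN2 with inversion, which turns the cis-bromohydrin into the trans ester; because 20 is a single enantiomer, the two enantiomers of 19 give diastereomeric esters, and their separation fixes the absolute configuration at C4 and C6 (assignment by X-ray diffraction using the two bromine atoms).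

Step 12
Reactants: 21 (3S,4S,6S)-4,10-dibromo-1,5,5,9-tetramethylspiro[5.5]undeca-1,9-dien-3-yl (2S)-2-methoxy-2-phenylacetate
Product: 22 (3S,4S,6S)-4,10-dibromo-1,5,5,9-tetramethylspiro[5.5]undeca-1,9-dien-3-ol
Conditions: i-Bu2AlH (3 equiv), CH2Cl2, −78 °C; aq potassium sodium tartrate (KNaC4H4O6)
Reagents that add atoms: none
Why: Reductive ester cleavage at low temperature releases the alcohol as an aluminium alkoxide, which avoids the alkoxide bases that could close the trans-bromohydrin to an epoxide; no stereocentre is touched and the alkyl and vinyl bromides are inert to the hydride at −78 °C.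

## Compound list

1 | 4-bromo-3,5-dimethylphenol | Cc1cc(O)cc(C)c1Br | starting material
2 | (4-bromo-3,5-dimethylphenoxy)tri(propan-2-yl)silane | Cc1cc(O[Si](C(C)C)(C(C)C)C(C)C)cc(C)c1Br | intermediate
3 | (4-bromobut-1-yn-1-yl)trimethylsilane | C[Si](C)(C)C#CCCBr | starting material
4 | bromo[4-(trimethylsilyl)but-3-yn-1-yl]zinc | C[Si](C)(C)C#CCC[Zn]Br | intermediate (not isolated)
5 | trimethyl{4-[2,6-dimethyl-4-(tri(propan-2-yl)silyloxy)phenyl]but-1-yn-1-yl}silane | Cc1cc(O[Si](C(C)C)(C(C)C)C(C)C)cc(C)c1CCC#C[Si](C)(C)C | intermediate
6 | [4-(but-3-yn-1-yl)-3,5-dimethylphenoxy]tri(propan-2-yl)silane | Cc1cc(O[Si](C(C)C)(C(C)C)C(C)C)cc(C)c1CCC#C | intermediate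
7 | ethyl chloroformate | CCOC(=O)Cl | starting material
8 | {4-[2,6-dimethyl-4-(tri(propan-2-yl)silyloxy)phenyl]but-1-yn-1-yl}lithium | Cc1cc(O[Si](C(C)C)(C(C)C)C(C)C)cc(C)c1CCC#C[Li] | intermediate (not isolated)
9 | ethyl 5-[2,6-dimethyl-4-(tri(propan-2-yl)silyloxy)phenyl]pent-2-ynoate | Cc1cc(O[Si](C(C)C)(C(C)C)C(C)C)cc(C)c1CCC#CC(=O)OCC | intermediate
10 | lithium methyl{(1E)-1-(ethoxycarbonyl)-4-[2,6-dimethyl-4-(tri(propan-2-yl)silyloxy)phenyl]-2-methylbut-1-en-1-yl}cuprate | Cc1cc(O[Si](C(C)C)(C(C)C)C(C)C)cc(C)c1CC/C(C)=C(/[Cu-]C)C(=O)OCC.[Li+] | intermediate (not isolated)
11 | ethyl (2E)-2-bromo-5-[2,6-dimethyl-4-(tri(propan-2-yl)silyloxy)phenyl]-3-methylpent-2-enoate | Cc1cc(O[Si](C(C)C)(C(C)C)C(C)C)cc(C)c1CC/C(C)=C(/Br)C(=O)OCC | intermediate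
12 | (2E)-2-bromo-5-[2,6-dimethyl-4-(tri(propan-2-yl)silyloxy)phenyl]-3-methylpent-2-en-1-ol | Cc1cc(O[Si](C(C)C)(C(C)C)C(C)C)cc(C)c1CC/C(C)=C(/Br)CO | intermediate
13 | {4-[(3E)-4-bromo-5-chloro-3-methylpent-3-en-1-yl]-3,5-dimethylphenoxy}tri(propan-2-yl)silane | Cc1cc(O[Si](C(C)C)(C(C)C)C(C)C)cc(C)c1CC/C(C)=C(/Br)CCl | intermediate (silyl-masked precursor of the key step)
14 | tetrabutylammonium 4-[(3E)-4-bromo-5-chloro-3-methylpent-3-en-1-yl]-3,5-dimethylphenolate (the free-phenol precursor in its reactive form) | CCCC[N+](CCCC)(CCCC)CCCC.Cc1cc([O-])cc(C)c1CC/C(C)=C(/Br)CCl | intermediate (not isolated)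
15 | 10-bromo-1,5,9-trimethylspiro[5.5]undeca-1,4,9-trien-3-one (achiral) | CC1=CC(=O)C=C(C)C12CCC(C)=C(Br)C2 | intermediate
16 | (±)-[(10-bromo-1,5,5,9-tetramethylspiro[5.5]undeca-1,3,9-trien-3-yl)oxy]trimethylsilane (racemate, 6S enantiomer drawn) | CC1=CC(O[Si](C)(C)C)=CC(C)(C)[C@]12CCC(C)=C(Br)C2 | intermediate (not isolated)
17 | rac-(4R,6S)-4,10-dibromo-1,5,5,9-tetramethylspiro[5.5]undeca-1,9-dien-3-one (racemate, one enantiomer drawn) | CC1=CC(=O)[C@H](Br)C(C)(C)[C@]12CCC(C)=C(Br)C2 | intermediate (not isolated)
18 | rac-(4S,6S)-4,10-dibromo-1,5,5,9-tetramethylspiro[5.5]undeca-1,9-dien-3-one (racemate, one enantiomer drawn) | CC1=CC(=O)[C@@H](Br)C(C)(C)[C@]12CCC(C)=C(Br)C2 | intermediate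
19 | rac-(3R,4S,6S)-4,10-dibromo-1,5,5,9-tetramethylspiro[5.5]undeca-1,9-dien-3-ol (racemate, one enantiomer drawn) | CC1=C[C@@H](O)[C@@H](Br)C(C)(C)[C@]12CCC(C)=C(Br)C2 | intermediate
20 | (2S)-2-methoxy-2-phenylacetic acid | CO[C@H](C(=O)O)c1ccccc1 | starting material
21 | (3S,4S,6S)-4,10-dibromo-1,5,5,9-tetramethylspiro[5.5]undeca-1,9-dien-3-yl (2S)-2-methoxy-2-phenylacetate | CC1=C[C@H](OC(=O)[C@@H](OC)c3ccccc3)[C@@H](Br)C(C)(C)[C@]12CCC(C)=C(Br)C2 | intermediate
22 | (3S,4S,6S)-4,10-dibromo-1,5,5,9-tetramethylspiro[5.5]undeca-1,9-dien-3-ol | CC1=C[C@H](O)[C@@H](Br)C(C)(C)[C@]12CCC(C)=C(Br)C2 | target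

## Step count and least certain steps

Total step count: 12 steps. Longest linear sequence: 12 steps, from 1 to 22; 3, 7 and 20 enter in steps 2, 4 and 11.

**Step 8 (key step).** The most likely failure is intermolecular O-alkylation and oligomerisation overtaking the ring closure, because a poorly solvated ammonium phenoxide reacts fastest at oxygen and the para carbon is flanked by two methyl groups. The fallback sets out from 13 and returns at 15. Buffered desilylation (Bu4NF with AcOH, THF, 0 °C) would give the free phenol 4-[(3E)-4-bromo-5-chloro-3-methylpent-3-en-1-yl]-3,5-dimethylphenol F1. Halide exchange (NaI, acetone) would give the more reactive allylic iodide 4-[(3E)-4-bromo-5-iodo-3-methylpent-3-en-1-yl]-3,5-dimethylphenol F2. F2 would then be cyclised as its potassium phenoxide in a hydrogen-bonding solvent that masks the oxygen (KOt-Bu, t-BuOH, 0.005 M, 50 to 80 °C), the classical medium for aryl participation, to give 15.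

**Step 9.** The most likely failure is incomplete or 1,2-directed methyl transfer, because the attacked β-carbon is fully substituted and lies beside the spiro centre, so a quaternary carbon is formed next to another one. A second concern is incomplete equilibration at C4. The fallback sets out from 15 and returns at 16, and separates carbon–carbon bond formation from enolate chemistry. A Lewis acid-activated organocopper (MeCu with BF3·OEt2, from CuI and MeLi, Et2O, −78 °C to −30 °C) with protic work-up would give the isolated enone (±)-10-bromo-1,5,5,9-tetramethylspiro[5.5]undeca-1,9-dien-3-one F3. Kinetic deprotonation at C4 with silylation (LiN(SiMe3)2, Me3SiCl, THF, −78 °C) would then give 16, from which bromination and equilibration proceed as in step 9.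

**Step 11.** The most likely failure is β-elimination across C3–C4, since the axial hydrogen on C4 is antiperiplanar to the activated axial C3–O bond and the basic Mitsunobu medium can remove it. The fallback sets out from 19 and returns at 21, and uses a discrete sulfonate with a weakly basic carboxylate. Mesylation (MsCl, Et3N, CH2Cl2, −20 °C) would give rac-(3R,4S,6S)-4,10-dibromo-1,5,5,9-tetramethylspiro[5.5]undeca-1,9-dien-3-yl methanesulfonate F4. Displacement with inversion by caesium (2S)-2-methoxy-2-phenylacetate F5 (from 20 and Cs2CO3; DMF, rt) would give 21 beside its diastereomer (3R,4R,6R)-4,10-dibromo-1,5,5,9-tetramethylspiro[5.5]undeca-1,9-dien-3-yl (2S)-2-methoxy-2-phenylacetate F9, which is removed by chromatography.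

**Step 10.** The most likely failure is poor facial selectivity of hydride delivery, because each face of the carbonyl has an axial neighbour (the methyl group on C5 on one side, the C7 methylene on the other). The fallback sets out from 18 and returns at 21, and places C3 under thermodynamic control so that no inversion is needed. Reduction without regard to selectivity (NaBH4, CeCl3·7H2O, MeOH, −40 °C) would be followed by equilibration of the epimeric alcohols through reversible hydride transfer (Al(Oi-Pr)3, catalytic acetone, toluene, 60 °C). This should favour the equatorial alcohol rac-(3S,4S,6S)-4,10-dibromo-1,5,5,9-tetramethylspiro[5.5]undeca-1,9-dien-3-ol F6, which is free of the syn-axial contact with the C5 methyl group. Acylation with retention (20, DCC, DMAP, CH2Cl2) and the same chromatographic separation as in step 11 would give 21.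

**Step 5.** The most likely failure is loss of alkene geometry through isomerisation of the alkenylcopper via its allenoate form before bromination; ring bromination by excess NBS is a lesser concern. The fallback sets out from 6 and returns at 11, and builds the alkene by olefination. Hydration of the alkyne (Ph3PAuNTf2 cat., aq MeOH, 50 °C) would give the methyl ketone 4-[2,6-dimethyl-4-(tri(propan-2-yl)silyloxy)phenyl]butan-2-one F7. Horner–Wadsworth–Emmons reaction with ethyl bromo(diethoxyphosphoryl)acetate (NaH, THF, 0 °C to rt) would give 11 together with its geometric isomer ethyl (2Z)-2-bromo-5-[2,6-dimethyl-4-(tri(propan-2-yl)silyloxy)phenyl]-3-methylpent-2-enoate F8. The two are separated by chromatography and assigned by nuclear Overhauser contacts between the C8 methylene and the ester-side group.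

## Further compounds

F1 | step 8 | 4-[(3E)-4-bromo-5-chloro-3-methylpent-3-en-1-yl]-3,5-dimethylphenol | Cc1cc(O)cc(C)c1CC/C(C)=C(/Br)CCl
F2 | step 8 | 4-[(3E)-4-bromo-5-iodo-3-methylpent-3-en-1-yl]-3,5-dimethylphenol | Cc1cc(O)cc(C)c1CC/C(C)=C(/Br)CI
F3 | step 9 | (±)-10-bromo-1,5,5,9-tetramethylspiro[5.5]undeca-1,9-dien-3-one (racemate, one enantiomer drawn) | CC1=CC(=O)CC(C)(C)[C@]12CCC(C)=C(Br)C2
F4 | step 11 | rac-(3R,4S,6S)-4,10-dibromo-1,5,5,9-tetramethylspiro[5.5]undeca-1,9-dien-3-yl methanesulfonate (racemate, one enantiomer drawn) | CC1=C[C@@H](OS(C)(=O)=O)[C@@H](Br)C(C)(C)[C@]12CCC(C)=C(Br)C2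
F5 | step 11 | caesium (2S)-2-methoxy-2-phenylacetate | CO[C@H](C(=O)[O-])c1ccccc1.[Cs+]
F9 | step 11 | (3R,4R,6R)-4,10-dibromo-1,5,5,9-tetramethylspiro[5.5]undeca-1,9-dien-3-yl (2S)-2-methoxy-2-phenylacetate | CC1=C[C@@H](OC(=O)[C@@H](OC)c3ccccc3)[C@H](Br)C(C)(C)[C@@]12CCC(C)=C(Br)C2
F6 | step 10 | rac-(3S,4S,6S)-4,10-dibromo-1,5,5,9-tetramethylspiro[5.5]undeca-1,9-dien-3-ol (racemate, one enantiomer drawn) | CC1=C[C@H](O)[C@@H](Br)C(C)(C)[C@]12CCC(C)=C(Br)C2
F7 | step 5 | 4-[2,6-dimethyl-4-(tri(propan-2-yl)silyloxy)phenyl]butan-2-one | Cc1cc(O[Si](C(C)C)(C(C)C)C(C)C)cc(C)c1CCC(C)=O
F8 | step 5 | ethyl (2Z)-2-bromo-5-[2,6-dimethyl-4-(tri(propan-2-yl)silyloxy)phenyl]-3-methylpent-2-enoate | Cc1cc(O[Si](C(C)C)(C(C)C)C(C)C)cc(C)c1CC/C(C)=C(\Br)C(=O)OCC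
A1 | alternative 1 | (6R)-3-ethoxy-5,5-dimethylspiro[5.5]undec-2-ene-1,10-dione 10-(ethane-1,2-diyl ketal) | O=C1C=C(OCC)CC(C)(C)[C@]12CCCC3(OCCO3)C2
A2 | alternative 1 | (4R)-3,3-dimethylspiro[3.5]nonane-1,6-dione 6-(ethane-1,2-diyl ketal) | O=C1CC(C)(C)[C@]12CCCC3(OCCO3)C2
A3 | alternative 1 | ethoxyethyne | CCOC#C
A4 | alternative 2 | (6S)-10-methoxy-1,5,5,9-tetramethylspiro[5.5]undeca-1,7,9-trien-3-one | CC1=CC(=O)CC(C)(C)[C@]12C=CC(C)=C(OC)C2
A5 | alternative 2 | (5Z)-6-iodo-2-(5-methoxy-4-methylcyclohexa-1,4-dien-1-yl)-2-methylhept-5-en-4-one | C/C(I)=C/C(=O)CC(C)(C)C1=CCC(C)=C(OC)C1
A6 | alternative 3 | (6R,11S)-10,11-dibromo-1,5,5,9-tetramethylspiro[5.5]undeca-1,9-dien-3-one | CC1=CC(=O)CC(C)(C)[C@]12CCC(C)=C(Br)[C@H]2Br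
A7 | alternative 3 | (5R)-2,6,10,10-tetramethylspiro[4.5]deca-1,6-dien-8-one | CC1=CC(=O)CC(C)(C)[C@]12CCC(C)=C2
A8 | alternative 3 | dibromocarbene | Br[C]Br
A9 | alternative 3 | (3E)-4-[(1S)-2,6,6-trimethylcyclohex-2-en-1-yl]but-3-en-2-one ((S)-α-ionone) | CC1=CCCC(C)(C)[C@@H]1/C=C/C(C)=O
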